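**Retrosynthetic overview**

1. The guanine C8–ring A bond is made last, by Suzuki–Miyaura coupling of a ring A pinacol boronate (ortho to the phenol oxygen) with 8-bromo-2'-deoxyguanosine; one acid treatment then removes the sugar, the MOM ether and both Boc groups.
2. The strategy rests on ring B: a bent para-phenylene with four CH positions whose only substituents are the diaryl ether oxygen and, para to it, the methylene to the piperazine carbon. It is cut into pyrone C3–C6 of a 5-substituted 2-pyrone plus the two carbons of the ethynyl ether of the ring A phenol, with CO2 as the leaving fragment.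
3. The precursor comes from a Negishi coupling of a serine-derived alkylzinc with 5-bromo-2H-pyran-2-one; the ynol ether comes from the ring A phenol through its dichlorovinyl ether.
4. The piperazine comes from LiAlH4 reduction of cyclo(L-Ser–L-ArAla). The ring A amino acid comes from O-benzylisovanillin by Horner–Wadsworth–Emmons olefination and asymmetric hydrogenation; L-serine supplies the second stereocentre.
5. Order of rings: ring A (bought), piperazine (steps 4–5), pyrone (bought, attached in step 13), ring B together with the 14-membered ring (step 14), guanine (attached in step 20).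

Key step: step 14

Remark on the chemistry: the 2-deoxyribosyl group of commercial 8-bromo-2'-deoxyguanosine serves as the N9 protecting group of 8-bromoguanine. The target is drawn as its N7-H tautomer, which is the same compound as the N9-H form. In the piperazine names, locant 2 is kept on the carbon that bears the ring A benzyl group throughout.

**Route**

Step 1
Reactants: 1 3-benzyloxy-4-methoxybenzaldehyde (O-benzylisovanillin); 2 methyl 2-(tert-butoxycarbonylamino)-2-(dimethoxyphosphoryl)acetate
Product: 3 methyl (Z)-3-(3-benzyloxy-4-methoxyphenyl)-2-(tert-butoxycarbonylamino)acrylate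
Conditions: DBU, CH2Cl2, 0 °C to rt
Reagents that add atoms: none
Why: Horner–Wadsworth–Emmons olefination of an aryl aldehyde with the phosphonoglycinate anion should give the (Z)-dehydroamino ester, the isomer needed for the enantioselective hydrogenation.

Step 2
Reactants: 3 methyl (Z)-3-(3-benzyloxy-4-methoxyphenyl)-2-(tert-butoxycarbonylamino)acrylate
Product: 4 methyl (S)-3-(3-benzyloxy-4-methoxyphenyl)-2-(tert-butoxycarbonylamino)propanoate
Conditions: H2 (4 bar), [Rh(cod)((S,S)-Et-DuPhos)]OTf (1 mol %), MeOH, rt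
Reagents that add atoms: none
Why: Rhodium-catalysed asymmetric hydrogenation of a chelating (Z)-α-acylamino acrylate, in which the (S,S)-Et-DuPhos ligand should direct H2 to one enamide face and so set the (S) centre of the L-amino acid, with the benzyl ether and Boc group untouched.

Step 3
Reactants: 4 methyl (S)-3-(3-benzyloxy-4-methoxyphenyl)-2-(tert-butoxycarbonylamino)propanoate; 5 N-Boc-L-serine
Product: 7 methyl (S)-3-(3-benzyloxy-4-methoxyphenyl)-2-[(S)-2-(tert-butoxycarbonylamino)-3-hydroxypropanamido]propanoate, via amine hydrochloride 6 (not isolated)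
Conditions: 4 M HCl in dioxane, rt; evaporate; then 5, EDC·HCl, HOBt, N-methylmorpholine, CH2Cl2, 0 °C to rt
Reagents that add atoms: none
Why: Acidolysis of the Boc group followed by carbodiimide/HOBt amide coupling, which tolerates the free serine hydroxyl and should not epimerise the urethane-protected serine.

Step 4
Reactants: 7 methyl (S)-3-(3-benzyloxy-4-methoxyphenyl)-2-[(S)-2-(tert-butoxycarbonylamino)-3-hydroxypropanamido]propanoate
Product: 9 (3S,6S)-3-(3-benzyloxy-4-methoxybenzyl)-6-(hydroxymethyl)piperazine-2,5-dione, via dipeptide amine hydrochloride 8 (not isolated)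
Conditions: 4 M HCl in dioxane, rt; evaporate; then N-methylmorpholine (1.1 equiv), AcOH (cat.), 2-butanol/toluene, reflux
Reagents that add atoms: none
Why: Boc removal frees the serine amine, which should close the diketopiperazine by 6-exo-trig aminolysis of the methyl ester (lactamisation) under buffered conditions that leave both α-centres intact.

Step 5
Reactants: 9 (3S,6S)-3-(3-benzyloxy-4-methoxybenzyl)-6-(hydroxymethyl)piperazine-2,5-dione
Product: 10 [(2R,5S)-5-(3-benzyloxy-4-methoxybenzyl)piperazin-2-yl]methanol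
Conditions: LiAlH4, THF, reflux; aqueous NaOH work-up
Reagents that add atoms: none
Why: Amide reduction with LiAlH4 should turn both lactam carbonyls into methylenes without touching a stereocentre or the benzyl ether; the serine-derived centre is named R only because CH2OH now outranks the ring CH2.

Step 6
Reactants: 10 [(2R,5S)-5-(3-benzyloxy-4-methoxybenzyl)piperazin-2-yl]methanol
Product: 11 dimethyl (2S,5R)-2-(3-benzyloxy-4-methoxybenzyl)-5-(hydroxymethyl)piperazine-1,4-dicarboxylate
Conditions: ClCO2Me (2.2 equiv), NaHCO3, CH2Cl2/H2O, 0 °C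
Reagents that add atoms: methyl chloroformate, COC(=O)Cl
Why: Schotten–Baumann N-acylation, in which the two secondary amines should react far faster than the primary alcohol; methyl carbamates are chosen because, unlike tert-butyl carbamates, they should survive the thermolysis of step 14.

Step 7
Reactants: 11 dimethyl (2S,5R)-2-(3-benzyloxy-4-methoxybenzyl)-5-(hydroxymethyl)piperazine-1,4-dicarboxylate
Product: 12 dimethyl (2S,5R)-2-(3-benzyloxy-4-methoxybenzyl)-5-[(tert-butyldimethylsilyloxy)methyl]piperazine-1,4-dicarboxylate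
Conditions: TBSCl, imidazole, CH2Cl2, rt
Reagents that add atoms: tert-butyldimethylsilyl chloride, CC(C)(C)[Si](C)(C)Cl
Why: Silylation of the primary alcohol, which blocks the alkoxide that could otherwise close an oxazolidinone onto the neighbouring carbamate under the basic conditions of steps 9 and 10.

Step 8
Reactants: 12 dimethyl (2S,5R)-2-(3-benzyloxy-4-methoxybenzyl)-5-[(tert-butyldimethylsilyloxy)methyl]piperazine-1,4-dicarboxylate
Product: 13 dimethyl (2S,5R)-2-(3-hydroxy-4-methoxybenzyl)-5-[(tert-butyldimethylsilyloxy)methyl]piperazine-1,4-dicarboxylate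
Conditions: H2 (1 atm), Pd/C, EtOAc/MeOH, rt
Reagents that add atoms: none
Why: Hydrogenolysis of the aryl benzyl ether should free the ring A phenol while carbamates and silyl ether stay in place.

Step 9
Reactants: 13 dimethyl (2S,5R)-2-(3-hydroxy-4-methoxybenzyl)-5-[(tert-butyldimethylsilyloxy)methyl]piperazine-1,4-dicarboxylate
Product: 14 dimethyl (2S,5R)-2-{3-[(E)-1,2-dichlorovinyloxy]-4-methoxybenzyl}-5-[(tert-butyldimethylsilyloxy)methyl]piperazine-1,4-dicarboxylate
Conditions: Cl2C=CHCl, K2CO3, DMF, 70 °C
Reagents that add atoms: trichloroethylene, ClC=C(Cl)Cl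
Why: Base-mediated vinylation of a phenol with trichloroethylene, in which K2CO3 forms dichloroacetylene in situ and the phenoxide adds to it, protonation giving the (E)-1,2-dichlorovinyl ether.

Step 10
Reactants: 14 dimethyl (2S,5R)-2-{3-[(E)-1,2-dichlorovinyloxy]-4-methoxybenzyl}-5-[(tert-butyldimethylsilyloxy)methyl]piperazine-1,4-dicarboxylate
Product: 17 dimethyl (2S,5R)-2-(3-ethynyloxy-4-methoxybenzyl)-5-[(tert-butyldimethylsilyloxy)methyl]piperazine-1,4-dicarboxylate, via chloroethynyl ether 15 (not isolated), via lithium acetylide 16 (not isolated)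
Conditions: n-BuLi (2.2 equiv), THF, −78 °C; then MeOH, −78 °C
Reagents that add atoms: none
Why: Dehydrochlorination to the chloroalkynyl ether followed by chlorine–lithium exchange (the ynol ether synthesis from dichlorovinyl ethers) is fast at −78 °C, where the hindered tertiary methyl carbamates and the silyl ether should be left alone by the slight excess of n-BuLi.

Step 11
Reactants: 17 dimethyl (2S,5R)-2-(3-ethynyloxy-4-methoxybenzyl)-5-[(tert-butyldimethylsilyloxy)methyl]piperazine-1,4-dicarboxylate
Product: 18 dimethyl (2S,5R)-2-(3-ethynyloxy-4-methoxybenzyl)-5-(hydroxymethyl)piperazine-1,4-dicarboxylate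
Conditions: Bu4NF, AcOH (1:1), THF, 0 °C
Reagents that add atoms: none
Why: Fluoride desilylation of the primary silyl ether, buffered so that the liberated alkoxide is protonated before it can attack the adjacent carbamate; the aryl ynol ether is inert to buffered fluoride.

Step 12
Reactants: 18 dimethyl (2S,5R)-2-(3-ethynyloxy-4-methoxybenzyl)-5-(hydroxymethyl)piperazine-1,4-dicarboxylate
Product: 19 dimethyl (2S,5R)-2-(3-ethynyloxy-4-methoxybenzyl)-5-(iodomethyl)piperazine-1,4-dicarboxylate
Conditions: PPh3, I2, imidazole (premixed), CH2Cl2, 0 °C to rt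
Reagents that add atoms: iodine, [I][I]
Why: Appel-type iodination by SN2 displacement at the primary carbon, which does not involve the stereocentre; premixing the reagents leaves no free iodine for the electron-rich alkyne.

Step 13
Reactants: 19 dimethyl (2S,5R)-2-(3-ethynyloxy-4-methoxybenzyl)-5-(iodomethyl)piperazine-1,4-dicarboxylate; 20 5-bromo-2H-pyran-2-one
Product: 22 dimethyl (2S,5S)-2-(3-ethynyloxy-4-methoxybenzyl)-5-[(2-oxo-2H-pyran-5-yl)methyl]piperazine-1,4-dicarboxylate, via alkylzinc iodide 21 (not isolated)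
Conditions: Zn dust (activated with I2), DMF, 0 °C to rt; then 20, Pd2(dba)3 (2.5 mol %), SPhos (10 mol %), rt to 40 °C
Reagents that add atoms: none
Why: Zinc insertion into the primary iodide gives a carbamate-stabilised β-amido alkylzinc that should undergo Negishi coupling with the bromopyrone after fast oxidative addition to zerovalent palladium; the descriptor changes from R to S by priority only.

Step 14
Reactants: 22 dimethyl (2S,5S)-2-(3-ethynyloxy-4-methoxybenzyl)-5-[(2-oxo-2H-pyran-5-yl)methyl]piperazine-1,4-dicarboxylate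
Product: 24 O-methylpiperazinomycin N,N'-bis(methyl carbamate), via bridged lactone cycloadduct 23 (not isolated)
Conditions: 1,2-dichlorobenzene (dry, degassed, 1 mM), BHT (0.1 equiv), 200 °C, sealed vessel
Reagents that add atoms: none
Why: On heating, the electron-rich ynol ether should add across pyrone C3 and C6 in an intramolecular inverse-electron-demand [4+2] cycloaddition to give the bridged lactone 23, which loses CO2 by retro-[4+2] and aromatises to ring B. The closest known reaction type is the 2-pyrone–alkyne Diels–Alder/decarboxylation benzannulation, established for heteroatom-substituted alkynes and, in its intramolecular form, for bent para-cyclophane arenes. Ring B (six-membered) closes by the cycloaddition itself through the new bonds C3–C(OAr) and C6–CH, and the 14-membered ring closes in the same event as a macrocyclic cycloaddition, the tether (pyrone C5–CH2–piperazine–CH2–ring A–O) spanning the two para positions. No stereocentre is formed in 24, since the two bridgehead centres of 23 vanish with CO2 and the piperazine centres are not touched. The step needs para rather than meta bridging, which the polarisation should secure because the nucleophilic terminal CH of the ynol ether bonds to the electrophilic C6 next to the ring oxygen and so puts the ether oxygen para to the C5 methylene; high dilution keeps the reaction intramolecular. In 23 the two tether-bearing carbons sit on separate etheno bridges inclined at about 120°, so the cyclophane strain is taken up only in the irreversible, aromatising loss of CO2.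

Step 15
Reactants: 24 O-methylpiperazinomycin N,N'-bis(methyl carbamate)
Product: 26 piperazinomycin, via tris(trimethylsilyl) intermediate 25 (not isolated)
Conditions: Me3SiI (excess), MeCN, 60 °C; then MeOH
Reagents that add atoms: none
Why: Silylation of the ether and carbamate oxygens followed by SN2 attack of iodide on the three O-methyl groups (iodotrimethylsilane dealkylation), then methanolysis and decarboxylation of the silyl carbamates, should free the phenol and both amines while the diaryl ether stays inert.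

Step 16
Reactants: 26 piperazinomycin
Product: 27 N,N'-di-Boc-piperazinomycin
Conditions: Boc2O (2.2 equiv), NaHCO3, THF/H2O, rt
Reagents that add atoms: di-tert-butyl dicarbonate, CC(C)(C)OC(=O)OC(=O)OC(C)(C)C
Why: Carbamoylation of the two secondary amines, which are far more nucleophilic than the phenol under bicarbonate conditions.

Step 17
Reactants: 27 N,N'-di-Boc-piperazinomycin
Product: 28 ring A bromide of N,N'-di-Boc-piperazinomycin (Br ortho to the phenol OH)
Conditions: NBS (1.0 equiv), i-Pr2NH (10 mol %), CH2Cl2, 0 °C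
Reagents that add atoms: N-bromosuccinimide, O=C1CCC(=O)N1Br
Why: Amine-catalysed ortho-selective electrophilic bromination of a phenol, which has one site only, because the other ortho carbon carries the diaryl ether oxygen and the para carbon the benzylic methylene.

Step 18
Reactants: 28 ring A bromide of N,N'-di-Boc-piperazinomycin
Product: 29 O-methoxymethyl ether of bromide 28
Conditions: NaH, MOMCl, THF/DMF, 0 °C
Reagents that add atoms: chloromethyl methyl ether, COCCl
Why: Williamson-type O-alkylation of the hindered phenoxide gives an acetal that shields the phenol during borylation and falls off in the final acid step.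

Step 19
Reactants: 29 O-methoxymethyl ether of bromide 28
Product: 30 ring A pinacol boronate
Conditions: B2pin2, Pd(dppf)Cl2 (5 mol %), KOAc, dioxane, 90 °C
Reagents that add atoms: bis(pinacolato)diboron, CC1(C)OB(OC1(C)C)B1OC(C)(C)C(C)(C)O1
Why: Miyaura borylation of an electron-rich aryl bromide, in which the weak acetate base avoids premature biaryl coupling and leaves the Boc and MOM groups intact.

Step 20
Reactants: 30 ring A pinacol boronate; 31 8-bromo-2'-deoxyguanosine
Product: 32 8-aryl-2'-deoxyguanosine (aryl = O-MOM-N,N'-di-Boc-piperazinomycin joined at the ring A carbon ortho to the MOM ether)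
Conditions: Pd(dppf)Cl2 (10 mol %), K3PO4, dioxane/DMF/H2O, 90 °C
Reagents that add atoms: none
Why: Suzuki–Miyaura coupling of an ortho-alkoxy arylboronate with the C8 bromide of an unprotected purine nucleoside, a coupling that tolerates the free amino, lactam and hydroxyl groups in aqueous base.

Step 21
Reactants: 32 8-aryl-2'-deoxyguanosine
Product: 33 guanipiperazine A
Conditions: 2 M HCl, THF/H2O, 50 °C; then aqueous NH3 to neutrality
Reagents that add atoms: none
Why: Acid-mediated global deprotection, in which N-Boc cleavage, MOM acetal hydrolysis and hydrolysis of the purine N9–C1' glycosidic bond (depurination, fast for 8-aryl-2'-deoxyguanosines) should occur together without touching the non-epimerisable piperazine centres.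

**Compound list**

1 | 3-benzyloxy-4-methoxybenzaldehyde | COc1ccc(C=O)cc1OCc1ccccc1 | starting material
2 | methyl 2-(tert-butoxycarbonylamino)-2-(dimethoxyphosphoryl)acetate (racemic) | COC(=O)C(NC(=O)OC(C)(C)C)P(=O)(OC)OC | starting material
3 | methyl (Z)-3-(3-benzyloxy-4-methoxyphenyl)-2-(tert-butoxycarbonylamino)acrylate | COC(=O)/C(NC(=O)OC(C)(C)C)=C/c1ccc(OC)c(OCc2ccccc2)c1 | intermediate
4 | methyl (S)-3-(3-benzyloxy-4-methoxyphenyl)-2-(tert-butoxycarbonylamino)propanoate | COC(=O)[C@H](Cc1ccc(OC)c(OCc2ccccc2)c1)NC(=O)OC(C)(C)C | intermediate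
5 | N-Boc-L-serine | CC(C)(C)OC(=O)N[C@@H](CO)C(=O)O | starting material
6 | methyl (S)-2-amino-3-(3-benzyloxy-4-methoxyphenyl)propanoate hydrochloride | COC(=O)[C@H](Cc1ccc(OC)c(OCc2ccccc2)c1)[NH3+].[Cl-] | intermediate
7 | methyl (S)-3-(3-benzyloxy-4-methoxyphenyl)-2-[(S)-2-(tert-butoxycarbonylamino)-3-hydroxypropanamido]propanoate | COC(=O)[C@H](Cc1ccc(OC)c(OCc2ccccc2)c1)NC(=O)[C@H](CO)NC(=O)OC(C)(C)C | intermediate
8 | methyl (S)-2-[(S)-2-amino-3-hydroxypropanamido]-3-(3-benzyloxy-4-methoxyphenyl)propanoate hydrochloride | COC(=O)[C@H](Cc1ccc(OC)c(OCc2ccccc2)c1)NC(=O)[C@H](CO)[NH3+].[Cl-] | intermediate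
9 | (3S,6S)-3-(3-benzyloxy-4-methoxybenzyl)-6-(hydroxymethyl)piperazine-2,5-dione | O=C1[C@H](Cc2ccc(OC)c(OCc3ccccc3)c2)NC(=O)[C@H](CO)N1 | intermediate
10 | [(2R,5S)-5-(3-benzyloxy-4-methoxybenzyl)piperazin-2-yl]methanol | C1[C@H](Cc2ccc(OC)c(OCc3ccccc3)c2)NC[C@H](CO)N1 | intermediate
11 | dimethyl (2S,5R)-2-(3-benzyloxy-4-methoxybenzyl)-5-(hydroxymethyl)piperazine-1,4-dicarboxylate | C1[C@H](Cc2ccc(OC)c(OCc3ccccc3)c2)N(C(=O)OC)C[C@H](CO)N1C(=O)OC | intermediate
12 | dimethyl (2S,5R)-2-(3-benzyloxy-4-methoxybenzyl)-5-[(tert-butyldimethylsilyloxy)methyl]piperazine-1,4-dicarboxylate | C1[C@H](Cc2ccc(OC)c(OCc3ccccc3)c2)N(C(=O)OC)C[C@H](CO[Si](C)(C)C(C)(C)C)N1C(=O)OC | intermediate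
13 | dimethyl (2S,5R)-2-(3-hydroxy-4-methoxybenzyl)-5-[(tert-butyldimethylsilyloxy)methyl]piperazine-1,4-dicarboxylate | C1[C@H](Cc2ccc(OC)c(O)c2)N(C(=O)OC)C[C@H](CO[Si](C)(C)C(C)(C)C)N1C(=O)OC | intermediate
14 | dimethyl (2S,5R)-2-{3-[(E)-1,2-dichlorovinyloxy]-4-methoxybenzyl}-5-[(tert-butyldimethylsilyloxy)methyl]piperazine-1,4-dicarboxylate | C1[C@H](Cc2ccc(OC)c(O/C(Cl)=C\Cl)c2)N(C(=O)OC)C[C@H](CO[Si](C)(C)C(C)(C)C)N1C(=O)OC | intermediate
15 | chloroethynyl ether corresponding to 14 | C1[C@H](Cc2ccc(OC)c(OC#CCl)c2)N(C(=O)OC)C[C@H](CO[Si](C)(C)C(C)(C)C)N1C(=O)OC | intermediate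
16 | lithium aryloxyacetylide | C1[C@H](Cc2ccc(OC)c(OC#C[Li])c2)N(C(=O)OC)C[C@H](CO[Si](C)(C)C(C)(C)C)N1C(=O)OC | intermediate
17 | dimethyl (2S,5R)-2-(3-ethynyloxy-4-methoxybenzyl)-5-[(tert-butyldimethylsilyloxy)methyl]piperazine-1,4-dicarboxylate | C1[C@H](Cc2ccc(OC)c(OC#C)c2)N(C(=O)OC)C[C@H](CO[Si](C)(C)C(C)(C)C)N1C(=O)OC | intermediate
18 | dimethyl (2S,5R)-2-(3-ethynyloxy-4-methoxybenzyl)-5-(hydroxymethyl)piperazine-1,4-dicarboxylate | C1[C@H](Cc2ccc(OC)c(OC#C)c2)N(C(=O)OC)C[C@H](CO)N1C(=O)OC | intermediate
19 | dimethyl (2S,5R)-2-(3-ethynyloxy-4-methoxybenzyl)-5-(iodomethyl)piperazine-1,4-dicarboxylate | C1[C@H](Cc2ccc(OC)c(OC#C)c2)N(C(=O)OC)C[C@H](CI)N1C(=O)OC | intermediate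
20 | 5-bromo-2H-pyran-2-one | O=c1ccc(Br)co1 | starting material
21 | alkylzinc iodide from 19 | C1[C@H](Cc2ccc(OC)c(OC#C)c2)N(C(=O)OC)C[C@H](C[Zn]I)N1C(=O)OC | intermediate
22 | dimethyl (2S,5S)-2-(3-ethynyloxy-4-methoxybenzyl)-5-[(2-oxo-2H-pyran-5-yl)methyl]piperazine-1,4-dicarboxylate | O=c1ccc(C[C@H]2CN(C(=O)OC)[C@H](CN2C(=O)OC)Cc3ccc(OC)c(OC#C)c3)co1 | intermediate
23 | macrocyclic 2-oxabicyclo[2.2.2]octa-5,7-dien-3-one cycloadduct (bridgeheads of either configuration) | COc1ccc2cc1OC1=CC3OC(=O)C1C=C3C[C@H]1CN(C(=O)OC)[C@H](CN1C(=O)OC)C2 | intermediate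
24 | O-methylpiperazinomycin N,N'-bis(methyl carbamate) | COc1ccc2cc1Oc1ccc(cc1)C[C@H]3CN(C(=O)OC)[C@H](CN3C(=O)OC)C2 | intermediate
25 | O-trimethylsilyl piperazinomycin N,N'-bis(trimethylsilyl carbamate) | C[Si](C)(C)Oc1ccc2cc1Oc1ccc(cc1)C[C@H]3CN(C(=O)O[Si](C)(C)C)[C@H](CN3C(=O)O[Si](C)(C)C)C2 | intermediate
26 | piperazinomycin | Oc1ccc2cc1Oc1ccc(cc1)C[C@H]3CN[C@H](CN3)C2 | intermediate
27 | N,N'-di-Boc-piperazinomycin | Oc1ccc2cc1Oc1ccc(cc1)C[C@H]3CN(C(=O)OC(C)(C)C)[C@H](CN3C(=O)OC(C)(C)C)C2 | intermediate
28 | N,N'-di-Boc-piperazinomycin brominated on ring A ortho to OH | Oc1c(Br)cc2cc1Oc1ccc(cc1)C[C@H]3CN(C(=O)OC(C)(C)C)[C@H](CN3C(=O)OC(C)(C)C)C2 | intermediate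
29 | O-methoxymethyl ether of 28 | COCOc1c(Br)cc2cc1Oc1ccc(cc1)C[C@H]3CN(C(=O)OC(C)(C)C)[C@H](CN3C(=O)OC(C)(C)C)C2 | intermediate
30 | ring A pinacol boronate | COCOc1c(B3OC(C)(C)C(C)(C)O3)cc2cc1Oc1ccc(cc1)C[C@H]3CN(C(=O)OC(C)(C)C)[C@H](CN3C(=O)OC(C)(C)C)C2 | intermediate
31 | 8-bromo-2'-deoxyguanosine | Nc1nc2n([C@H]3C[C@@H]([C@H](O3)CO)O)c(Br)nc2c(=O)[nH]1 | starting material
32 | 8-aryl-2'-deoxyguanosine carrying the protected piperazinomycin unit | Nc1nc2n([C@H]3C[C@@H]([C@H](O3)CO)O)c(-c3cc4cc(c3OCOC)Oc3ccc(cc3)C[C@H]3CN(C(=O)OC(C)(C)C)[C@H](CN3C(=O)OC(C)(C)C)C4)nc2c(=O)[nH]1 | intermediate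
33 | guanipiperazine A | Nc1nc2nc(-c3cc4cc(c3O)Oc3ccc(cc3)C[C@H]3CN[C@H](CN3)C4)[nH]c2c(=O)[nH]1 | target

**Step count**

Total steps: 21. Longest linear sequence: 21 steps (1 to 33); the other starting materials 2, 5, 20 and 31 are bought and used as such.

**Steps most likely to fail**

Step 14. Three processes may defeat it: the terminal ynol ether may decompose or oligomerise thermally before it cycloadds; the cycloaddition may take the meta course and give the less strained 13-membered metacyclophane; or the tether may not reach the transition state at a temperature that the carbamates tolerate. The fallback gives up the benzannulation and closes the macrocycle by an intramolecular Ullmann diaryl ether synthesis, with ring B bought as an arene. It sets out from alcohol 11. Appel iodination (PPh3, I2, imidazole) should give the benzyl ether iodide F1. Zinc insertion (Zn dust, DMF) gives the alkylzinc iodide F2, which is coupled at the C–I bond of 1-bromo-4-iodobenzene (Pd2(dba)3, SPhos, rt) to give the 4-bromobenzyl piperazine F3. Debenzylation with BCl3 and pentamethylbenzene (CH2Cl2, −78 °C), which spares the aryl bromide, gives the bromo phenol F4. Ring closure with CuBr·SMe2 and Cs2CO3 in pyridine at 130 °C under high dilution should then give 24, where the route is rejoined at step 15.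

Step 13. The alkylzinc may lose the carbamate nitrogen by β-elimination, or it may be protonated by the acetylenic C–H, and palladium may consume the terminal ynol ether by insertion or alkynyl coupling. The fallback carries the alkyne as its C-silyl derivative through the halogenation and the coupling and unveils the C–H only afterwards. It sets out from dichlorovinyl ether 14: n-BuLi at −78 °C followed by i-Pr3SiOTf should give the C-triisopropylsilyl ynol ether F5. Selective O-desilylation with pyridine-buffered HF·pyridine (THF, 0 °C) gives the alcohol F6, and Appel iodination gives the iodide F7. Zinc insertion at 0 °C gives the alkylzinc iodide F8, and Negishi coupling with 20 gives the silylated pyrone F9. Buffered Bu4NF/AcOH (THF, 0 °C) then removes the silyl group to give 22, which goes on to step 14.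

Step 10. n-BuLi may add to the methyl carbamate carbonyls in competition with elimination and chlorine–lithium exchange. The fallback makes the ynol ether with a non-nucleophilic amide base from a bromovinyl ether. It sets out from phenol 13: copper-mediated O-vinylation (Cu(OAc)2, pyridine, 2,4,6-trivinylcyclotriboroxane–pyridine complex, CH2Cl2, air, rt) should give the aryl vinyl ether F10. Bromine at −78 °C gives the 1,2-dibromoethyl ether F11, which is not isolated and on treatment with DBU loses HBr to give the 2-bromovinyl ether F12 as an E/Z mixture. LiN(i-Pr)2 (2.2 equiv, THF, −78 °C, then MeOH) should then eliminate HBr to give 17, where the route is rejoined at step 11.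

**Further compounds**

F1 | step 14 | dimethyl (2S,5R)-2-(3-benzyloxy-4-methoxybenzyl)-5-(iodomethyl)piperazine-1,4-dicarboxylate | C1[C@H](Cc2ccc(OC)c(OCc3ccccc3)c2)N(C(=O)OC)C[C@H](CI)N1C(=O)OC
F2 | step 14 | alkylzinc iodide from F1 | C1[C@H](Cc2ccc(OC)c(OCc3ccccc3)c2)N(C(=O)OC)C[C@H](C[Zn]I)N1C(=O)OC
F3 | step 14 | dimethyl (2S,5S)-2-(3-benzyloxy-4-methoxybenzyl)-5-(4-bromobenzyl)piperazine-1,4-dicarboxylate | C1[C@H](Cc2ccc(OC)c(OCc3ccccc3)c2)N(C(=O)OC)C[C@H](Cc2ccc(Br)cc2)N1C(=O)OC
F4 | step 14 | dimethyl (2S,5S)-2-(3-hydroxy-4-methoxybenzyl)-5-(4-bromobenzyl)piperazine-1,4-dicarboxylate | C1[C@H](Cc2ccc(OC)c(O)c2)N(C(=O)OC)C[C@H](Cc2ccc(Br)cc2)N1C(=O)OC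
F5 | step 13 | dimethyl (2S,5R)-2-{4-methoxy-3-[(triisopropylsilyl)ethynyloxy]benzyl}-5-[(tert-butyldimethylsilyloxy)methyl]piperazine-1,4-dicarboxylate | C1[C@H](Cc2ccc(OC)c(OC#C[Si](C(C)C)(C(C)C)C(C)C)c2)N(C(=O)OC)C[C@H](CO[Si](C)(C)C(C)(C)C)N1C(=O)OC
F6 | step 13 | dimethyl (2S,5R)-2-{4-methoxy-3-[(triisopropylsilyl)ethynyloxy]benzyl}-5-(hydroxymethyl)piperazine-1,4-dicarboxylate | C1[C@H](Cc2ccc(OC)c(OC#C[Si](C(C)C)(C(C)C)C(C)C)c2)N(C(=O)OC)C[C@H](CO)N1C(=O)OC
F7 | step 13 | dimethyl (2S,5R)-2-{4-methoxy-3-[(triisopropylsilyl)ethynyloxy]benzyl}-5-(iodomethyl)piperazine-1,4-dicarboxylate | C1[C@H](Cc2ccc(OC)c(OC#C[Si](C(C)C)(C(C)C)C(C)C)c2)N(C(=O)OC)C[C@H](CI)N1C(=O)OC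
F8 | step 13 | alkylzinc iodide from F7 | C1[C@H](Cc2ccc(OC)c(OC#C[Si](C(C)C)(C(C)C)C(C)C)c2)N(C(=O)OC)C[C@H](C[Zn]I)N1C(=O)OC
F9 | step 13 | dimethyl (2S,5S)-2-{4-methoxy-3-[(triisopropylsilyl)ethynyloxy]benzyl}-5-[(2-oxo-2H-pyran-5-yl)methyl]piperazine-1,4-dicarboxylate | O=c1ccc(C[C@H]2CN(C(=O)OC)[C@H](CN2C(=O)OC)Cc3ccc(OC)c(OC#C[Si](C(C)C)(C(C)C)C(C)C)c3)co1
F10 | step 10 | dimethyl (2S,5R)-2-(4-methoxy-3-vinyloxybenzyl)-5-[(tert-butyldimethylsilyloxy)methyl]piperazine-1,4-dicarboxylate | C1[C@H](Cc2ccc(OC)c(OC=C)c2)N(C(=O)OC)C[C@H](CO[Si](C)(C)C(C)(C)C)N1C(=O)OC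
F11 | step 10 | 1,2-dibromoethyl ether from F10 (both epimers at the new CHBr carbon) | C1[C@H](Cc2ccc(OC)c(OC(Br)CBr)c2)N(C(=O)OC)C[C@H](CO[Si](C)(C)C(C)(C)C)N1C(=O)OC
F12 | step 10 | 2-bromovinyl ether (E/Z mixture) | C1[C@H](Cc2ccc(OC)c(OC=CBr)c2)N(C(=O)OC)C[C@H](CO[Si](C)(C)C(C)(C)C)N1C(=O)OC
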